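A direct plan would make the 4,4-disubstituted cycloheptenone A1 from 3-methylcyclohex-2-enone by conjugate addition of the side chain and a one-carbon ring expansion. It would then add a silylated alkenyl group at the ring carbon next to the quaternary centre and alkylate the enolate to reach A2. After dehydrogenation and hydroxymethylation it would end with C–O coupling of the alkenyl iodide A3 with 3-methylbut-2-enoic acid. Its weakest steps would be:
- the alkenyl conjugate addition beside the quaternary carbon, because methyl and chain are almost equal in size, so the ring would give no facial bias and a catalyst would have to impose it at a hindered β-carbon;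
- the ring expansion, because it would spend several operations without creating stereochemistry;
- the coupling of an alkenyl iodide with a carboxylate, because this bond formation has no direct precedent.

The route rests on the C5–C6 bond. C5, with its methyl group and 4-methylpentyl chain, is C3 of geraniol, so an enantioselective Ireland–Claisen rearrangement of a geranyl ester forms C5–C6 and turns the E geometry of the 2,3-double bond into the relative configuration of the quaternary carbon and its tertiary neighbour, while a chiral boron controller sets the absolute sense. The ester carbons become C6, C7, C1 and Cα. The seven-membered ring is closed last by metathesis at C2=C3, and the enol ester comes from an alkenyltrifluoroborate by a known copper coupling. No conjugate addition beside the quaternary carbon, no ring expansion and no alkenyl iodide coupling remain.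

Key step: step 2

Atom labels: ring carbons as in the target, C1 (C=O), C2 (bears CH2OH), C3, C4, C5 (quaternary), C6, C7; Cα and Cβ are the two carbons of the enol ester arm on C6.

Assumption: the (R,R) enantiomer of the boron controller is taken to deliver acid 5 as drawn; if its facial preference were the reverse, the (S,S) enantiomer would be used and nothing else would change.

Assumption: the bromide 14 and the bromide 18 are taken as purchasable.

Step 1
Reactants: 1 geraniol [(2E)-3,7-dimethylocta-2,6-dien-1-ol]; 2 3-cyanopropanoic acid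
Product: 3 (2E)-3,7-dimethylocta-2,6-dien-1-yl 3-cyanopropanoate
Conditions: DCC, DMAP (5 mol %), CH2Cl2, 0 °C to rt
Reagents that add atoms: none
Why: Steglich esterification of the primary allylic alcohol, which forms no stereocentre and leaves the E-2,3-double bond untouched.

Step 2
Reactants: 3 (2E)-3,7-dimethylocta-2,6-dien-1-yl 3-cyanopropanoate
Product: 5 (2S,3S)-2-(cyanomethyl)-3-ethenyl-3,7-dimethyloct-6-enoic acid, via boron ketene acetal 4 (not isolated)
Conditions: (R,R)-N,N′-(1,2-diphenylethane-1,2-diyl)bis[3,5-bis(trifluoromethyl)benzenesulfonamide], BBr3, CH2Cl2, rt, then evacuation; 3, Et3N, toluene/hexane, −78 °C, then 4 °C; aqueous acid work-up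
Reagents that add atoms: none
Why: The bromoborane binds the ester carbonyl, Et3N removes an α-hydrogen, and the E(O) boron ketene acetal 4 (cyanomethyl group trans to O–B) rearranges by a [3,3]-sigmatropic shift through a chair transition state in which the allylic C–O bond breaks as the C5–C6 bond forms. The closest known reaction type is the enantioselective Ireland–Claisen rearrangement of achiral allylic esters mediated by chiral diazaborolidines, which has precedent with 3,3-disubstituted allyl esters that give quaternary carbons. No ring is closed here; ring closure is left to step 8. The relative configuration of C5 and C6 follows from the chair with the E-trisubstituted alkene (chain equatorial, methyl axial) and the E(O) ketene acetal (cyanomethyl axial), and the absolute configuration is set by the C2-symmetric sulfonamide ligand on boron, which shields one face of the ketene acetal. The step needs enolisation at the ester and not beside the nitrile, which the more basic ester carbonyl secures by being the site that boron binds, and it needs the 2,3- and not the 6,7-double bond to react, which the six-atom array secures.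

Step 3
Reactants: 5 (2S,3S)-2-(cyanomethyl)-3-ethenyl-3,7-dimethyloct-6-enoic acid
Product: 8 (4S)-4-[(3S)-3,7-dimethylocta-1,6-dien-3-yl]oxolan-2-one, via mixed anhydride 6 (not isolated), via hydroxy nitrile 7 (not isolated)
Conditions: i-BuOCOCl, N-methylmorpholine, THF, −15 °C; NaBH4, H2O, 0 °C; then 1 M HCl, THF, rt to 40 °C
Reagents that add atoms: water O
Why: Chemoselective reduction of the acid through its mixed carbonic anhydride with NaBH4, which spares nitrile and alkenes, followed by acid-mediated cyclisation of the γ-hydroxy nitrile through the iminolactone (Pinner-type) to the γ-lactone, in which C1 is the carbonyl and Cα carries the ring oxygen; both stereocentres are untouched.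

Step 4
Reactants: 8 (4S)-4-[(3S)-3,7-dimethylocta-1,6-dien-3-yl]oxolan-2-one
Product: 10 (4S)-4-[(3S)-1-hydroxy-3,7-dimethyloct-6-en-3-yl]oxolan-2-one, via alkylborane 9 (not isolated)
Conditions: 9-BBN, THF, rt; then 30% H2O2, aq. NaOAc, 0 °C to rt
Reagents that add atoms: hydrogen peroxide OO
Why: Anti-Markovnikov hydroboration–oxidation, in which 9-BBN selects the monosubstituted vinyl group over the trisubstituted 6,7-double bond and the buffered oxidation spares the lactone; no stereocentre is formed.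

Step 5
Reactants: 10 (4S)-4-[(3S)-1-hydroxy-3,7-dimethyloct-6-en-3-yl]oxolan-2-one
Product: 11 (4S)-4-[(3S)-1,7-dihydroxy-3,7-dimethyloctan-3-yl]oxolan-2-one
Conditions: cobalt bis(acetylacetonate) Co(acac)2 (20 mol %), PhSiH3, O2 (1 atm), THF, rt
Reagents that add atoms: dioxygen O=O
Why: Mukaiyama hydration (hydrogen-atom transfer from a cobalt hydride to the trisubstituted alkene, capture of the tertiary radical by O2 and reduction of the peroxide), which gives the Markovnikov tertiary alcohol of the side chain and leaves lactone and primary alcohol alone.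

Step 6
Reactants: 11 (4S)-4-[(3S)-1,7-dihydroxy-3,7-dimethyloctan-3-yl]oxolan-2-one
Product: 13 (4S)-4-[(4S)-8-hydroxy-4,8-dimethylnon-1-en-4-yl]oxolan-2-one, via aldehyde 12 (not isolated)
Conditions: Dess–Martin periodinane, NaHCO3, CH2Cl2, 0 °C to rt, filtration; then Ph3PCH3Br, KN(SiMe3)2, THF, −78 to 0 °C
Reagents that add atoms: methyltriphenylphosphonium bromide C[P+](c1ccccc1)(c1ccccc1)c1ccccc1.[Br-]
Why: Dess–Martin oxidation of the primary alcohol (the tertiary one cannot react) and Wittig methylenation of the crude aldehyde turn the two-carbon arm on C5 into the allyl group C4–C3 needed for ring closure; an extra equivalent of ylide covers the tertiary alcohol and the lactone is not attacked at low temperature.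

Step 7
Reactants: 13 (4S)-4-[(4S)-8-hydroxy-4,8-dimethylnon-1-en-4-yl]oxolan-2-one; 14 [(2-bromoprop-2-en-1-yl)oxy](tert-butyl)dimethylsilane
Product: 16 (5S,6S)-2-({[tert-butyl(dimethyl)silyl]oxy}methyl)-10-hydroxy-6,10-dimethyl-6-(prop-2-en-1-yl)-5-{[(triethylsilyl)oxy]methyl}undec-1-en-3-one, via alkenyllithium 15 (not isolated)
Conditions: 14, t-BuLi (2 equiv per 14), Et2O, −78 °C; then 13 (0.45 equiv), −78 °C; then Et3SiCl, −78 to −20 °C; NH4Cl work-up
Reagents that add atoms: chlorotriethylsilane CC[Si](Cl)(CC)CC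
Why: Bromine–lithium exchange and single addition of the alkenyllithium to the γ-lactone, whose tetrahedral lithium alkoxide resists a second addition at −78 °C, followed by O-silylation of the released primary alkoxide (the hindered tertiary alkoxide is protonated on work-up); this brings in C2 with its oxygenated carbon and makes C1 the ketone.

Step 8
Reactants: 16 (5S,6S)-2-({[tert-butyl(dimethyl)silyl]oxy}methyl)-10-hydroxy-6,10-dimethyl-6-(prop-2-en-1-yl)-5-{[(triethylsilyl)oxy]methyl}undec-1-en-3-one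
Product: 17 (5S,6S)-2-({[tert-butyl(dimethyl)silyl]oxy}methyl)-5-(4-hydroxy-4-methylpentyl)-5-methyl-6-{[(triethylsilyl)oxy]methyl}cyclohept-2-en-1-one
Conditions: second-generation Hoveyda–Grubbs catalyst (5 mol %), toluene, 80 °C, high dilution
Reagents that add atoms: none
Why: Ring-closing olefin metathesis between the terminal allyl group and the 1,1-disubstituted enone double bond closes the seven-membered ring at C2=C3 with loss of ethene; the catalyst loads on the allyl group and no other alkene is left in the molecule.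

Step 9
Reactants: 17 (5S,6S)-2-({[tert-butyl(dimethyl)silyl]oxy}methyl)-5-(4-hydroxy-4-methylpentyl)-5-methyl-6-{[(triethylsilyl)oxy]methyl}cyclohept-2-en-1-one; 18 3-bromo-2-methoxyprop-1-ene
Product: 20 (5S,6S,7S)-2-({[tert-butyl(dimethyl)silyl]oxy}methyl)-6-(hydroxymethyl)-5-(4-hydroxy-4-methylpentyl)-5-methyl-7-(2-oxopropyl)cyclohept-2-en-1-one, via enol ether 19 (not isolated)
Conditions: LiN(i-Pr)2 (2.2 equiv), THF, −78 °C; 18, DMPU, −78 to −40 °C; then 1 M HCl, THF, 0 °C
Reagents that add atoms: water O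
Why: Kinetic deprotonation of the enone at the α′ carbon C7 and alkylation of the lithium enolate by the allylic bromide anti to the neighbouring C6 substituent set C7 trans to the C6 arm, and mild acid then hydrolyses the methyl enol ether to the methyl ketone and removes the primary triethylsilyl group.

Step 10
Reactants: 20 (5S,6S,7S)-2-({[tert-butyl(dimethyl)silyl]oxy}methyl)-6-(hydroxymethyl)-5-(4-hydroxy-4-methylpentyl)-5-methyl-7-(2-oxopropyl)cyclohept-2-en-1-one
Product: 21 (1S,2S,7S)-5-({[tert-butyl(dimethyl)silyl]oxy}methyl)-2-(4-hydroxy-4-methylpentyl)-2-methyl-6-oxo-7-(2-oxopropyl)cyclohept-4-ene-1-carbaldehyde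
Conditions: Dess–Martin periodinane, NaHCO3, CH2Cl2, 0 °C
Reagents that add atoms: none
Why: Dess–Martin oxidation of the only primary alcohol under buffered, base-free conditions, so that C6 (now α to the aldehyde) and C7 should not epimerise.

Step 11
Reactants: 21 (1S,2S,7S)-5-({[tert-butyl(dimethyl)silyl]oxy}methyl)-2-(4-hydroxy-4-methylpentyl)-2-methyl-6-oxo-7-(2-oxopropyl)cyclohept-4-ene-1-carbaldehyde
Product: 22 (5S,6S,7S)-2-({[tert-butyl(dimethyl)silyl]oxy}methyl)-5-(4-hydroxy-4-methylpentyl)-5-methyl-7-(2-oxopropyl)-6-[(E)-2-(4,4,5,5-tetramethyl-1,3,2-dioxaborolan-2-yl)ethenyl]cyclohept-2-en-1-one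
Conditions: CrCl2 (8 equiv), LiI (4 equiv), Cl2CHB(pin) (2 equiv), THF, rt
Reagents that add atoms: 2-(dichloromethyl)-4,4,5,5-tetramethyl-1,3,2-dioxaborolane ClC(Cl)B1OC(C)(C)C(C)(C)O1
Why: Takai–Utimoto boron olefination, in which the geminal dichromium reagent adds to the aldehyde and eliminates to the E-alkenylboronate (this adds Cβ) and ignores both ketones.

Step 12
Reactants: 22 (5S,6S,7S)-2-({[tert-butyl(dimethyl)silyl]oxy}methyl)-5-(4-hydroxy-4-methylpentyl)-5-methyl-7-(2-oxopropyl)-6-[(E)-2-(4,4,5,5-tetramethyl-1,3,2-dioxaborolan-2-yl)ethenyl]cyclohept-2-en-1-one; 23 3-methylbut-2-enoic acid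
Product: 25 (5S,6S,7S)-2-({[tert-butyl(dimethyl)silyl]oxy}methyl)-5-(4-hydroxy-4-methylpentyl)-5-methyl-6-[(E)-2-(3-methylbut-2-enoyloxy)ethenyl]-7-(2-oxopropyl)cyclohept-2-en-1-one, via trifluoroborate 24 (not isolated)
Conditions: KHF2, MeOH/H2O, rt, then evaporation; 23, CuBr (10 mol %), DMAP (20 mol %), 4 Å MS, O2 (1 atm), CH2Cl2, 40 °C
Reagents that add atoms: none
Why: Conversion into the potassium alkenyltrifluoroborate and copper-catalysed oxidative C–O coupling with the carboxylic acid (Chan–Lam-type coupling of alkenyltrifluoroborates with carboxylic acids), which should keep the E geometry and leave the ketones, the tertiary alcohol and the silyl ether alone.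

Step 13
Reactants: 25 (5S,6S,7S)-2-({[tert-butyl(dimethyl)silyl]oxy}methyl)-5-(4-hydroxy-4-methylpentyl)-5-methyl-6-[(E)-2-(3-methylbut-2-enoyloxy)ethenyl]-7-(2-oxopropyl)cyclohept-2-en-1-one
Product: 26 (5S,6S,7S)-2-(hydroxymethyl)-5-(4-hydroxy-4-methylpentyl)-5-methyl-6-[(E)-2-(3-methylbut-2-enoyloxy)ethenyl]-7-(2-oxopropyl)cyclohept-2-en-1-one (CNP0359016.1)
Conditions: HF·pyridine, pyridine, THF, 0 °C
Reagents that add atoms: none
Why: Fluoride-mediated cleavage of the primary tert-butyldimethylsilyl ether under buffered conditions, which the enol ester, the enone and the tertiary alcohol should survive.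

Compound list
1 | geraniol, (2E)-3,7-dimethylocta-2,6-dien-1-ol | CC(C)=CCC/C(C)=C/CO | starting material
2 | 3-cyanopropanoic acid | N#CCCC(=O)O | starting material
3 | (2E)-3,7-dimethylocta-2,6-dien-1-yl 3-cyanopropanoate | CC(C)=CCC/C(C)=C/COC(=O)CCC#N | intermediate
4 | E(O) boron ketene acetal of 3 bearing the (4R,5R)-4,5-diphenyl-1,3-bis{[3,5-bis(trifluoromethyl)phenyl]sulfonyl}-1,3,2-diazaborolidin-2-yl group on oxygen | N#CC/C=C(\OC/C=C(C)/CCC=C(C)C)OB1N(S(=O)(=O)c2cc(cc(c2)C(F)(F)F)C(F)(F)F)[C@H](c2ccccc2)[C@@H](c2ccccc2)N1S(=O)(=O)c1cc(cc(c1)C(F)(F)F)C(F)(F)F | intermediate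
5 | (2S,3S)-2-(cyanomethyl)-3-ethenyl-3,7-dimethyloct-6-enoic acid | OC(=O)[C@@H](CC#N)[C@](C)(C=C)CCC=C(C)C | intermediate
6 | (2S,3S)-2-(cyanomethyl)-3-ethenyl-3,7-dimethyloct-6-enoic 2-methylpropyl carbonic anhydride | CC(C)COC(=O)OC(=O)[C@@H](CC#N)[C@](C)(C=C)CCC=C(C)C | intermediate
7 | (3S,4S)-4-ethenyl-3-(hydroxymethyl)-4,8-dimethylnon-7-enenitrile | N#CC[C@H](CO)[C@](C)(C=C)CCC=C(C)C | intermediate
8 | (4S)-4-[(3S)-3,7-dimethylocta-1,6-dien-3-yl]oxolan-2-one | O=C1C[C@H](CO1)[C@](C)(C=C)CCC=C(C)C | intermediate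
9 | 9-{(3R)-3,7-dimethyl-3-[(3S)-5-oxooxolan-3-yl]oct-6-en-1-yl}-9-borabicyclo[3.3.1]nonane | O=C1C[C@H](CO1)[C@](C)(CCB1C2CCCC1CCC2)CCC=C(C)C | intermediate
10 | (4S)-4-[(3S)-1-hydroxy-3,7-dimethyloct-6-en-3-yl]oxolan-2-one | O=C1C[C@H](CO1)[C@](C)(CCO)CCC=C(C)C | intermediate
11 | (4S)-4-[(3S)-1,7-dihydroxy-3,7-dimethyloctan-3-yl]oxolan-2-one | O=C1C[C@H](CO1)[C@](C)(CCO)CCCC(C)(C)O | intermediate
12 | (3S)-7-hydroxy-3,7-dimethyl-3-[(3S)-5-oxooxolan-3-yl]octanal | O=C1C[C@H](CO1)[C@](C)(CC=O)CCCC(C)(C)O | intermediate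
13 | (4S)-4-[(4S)-8-hydroxy-4,8-dimethylnon-1-en-4-yl]oxolan-2-one | O=C1C[C@H](CO1)[C@](C)(CC=C)CCCC(C)(C)O | intermediate
14 | [(2-bromoprop-2-en-1-yl)oxy](tert-butyl)dimethylsilane | C=C(Br)CO[Si](C)(C)C(C)(C)C | starting material
15 | {3-[(tert-butyldimethylsilyl)oxy]prop-1-en-2-yl}lithium | [Li]C(=C)CO[Si](C)(C)C(C)(C)C | intermediate
16 | (5S,6S)-2-({[tert-butyl(dimethyl)silyl]oxy}methyl)-10-hydroxy-6,10-dimethyl-6-(prop-2-en-1-yl)-5-{[(triethylsilyl)oxy]methyl}undec-1-en-3-one | C=C(CO[Si](C)(C)C(C)(C)C)C(=O)C[C@H](CO[Si](CC)(CC)CC)[C@](C)(CC=C)CCCC(C)(C)O | intermediate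
17 | (5S,6S)-2-({[tert-butyl(dimethyl)silyl]oxy}methyl)-5-(4-hydroxy-4-methylpentyl)-5-methyl-6-{[(triethylsilyl)oxy]methyl}cyclohept-2-en-1-one | C1C(=O)C(CO[Si](C)(C)C(C)(C)C)=CC[C@](C)(CCCC(C)(C)O)[C@H]1CO[Si](CC)(CC)CC | intermediate
18 | 3-bromo-2-methoxyprop-1-ene | COC(=C)CBr | starting material
19 | (5S,6S,7S)-2-({[tert-butyl(dimethyl)silyl]oxy}methyl)-5-(4-hydroxy-4-methylpentyl)-7-(2-methoxyprop-2-en-1-yl)-5-methyl-6-{[(triethylsilyl)oxy]methyl}cyclohept-2-en-1-one | COC(=C)C[C@@H]1C(=O)C(CO[Si](C)(C)C(C)(C)C)=CC[C@](C)(CCCC(C)(C)O)[C@H]1CO[Si](CC)(CC)CC | intermediate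
20 | (5S,6S,7S)-2-({[tert-butyl(dimethyl)silyl]oxy}methyl)-6-(hydroxymethyl)-5-(4-hydroxy-4-methylpentyl)-5-methyl-7-(2-oxopropyl)cyclohept-2-en-1-one | CC(=O)C[C@@H]1C(=O)C(CO[Si](C)(C)C(C)(C)C)=CC[C@](C)(CCCC(C)(C)O)[C@H]1CO | intermediate
21 | (1S,2S,7S)-5-({[tert-butyl(dimethyl)silyl]oxy}methyl)-2-(4-hydroxy-4-methylpentyl)-2-methyl-6-oxo-7-(2-oxopropyl)cyclohept-4-ene-1-carbaldehyde | CC(=O)C[C@@H]1C(=O)C(CO[Si](C)(C)C(C)(C)C)=CC[C@](C)(CCCC(C)(C)O)[C@H]1C=O | intermediate
22 | (5S,6S,7S)-2-({[tert-butyl(dimethyl)silyl]oxy}methyl)-5-(4-hydroxy-4-methylpentyl)-5-methyl-7-(2-oxopropyl)-6-[(E)-2-(4,4,5,5-tetramethyl-1,3,2-dioxaborolan-2-yl)ethenyl]cyclohept-2-en-1-one | CC(=O)C[C@@H]1C(=O)C(CO[Si](C)(C)C(C)(C)C)=CC[C@](C)(CCCC(C)(C)O)[C@H]1/C=C/B1OC(C)(C)C(C)(C)O1 | intermediate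
23 | 3-methylbut-2-enoic acid | CC(C)=CC(=O)O | starting material
24 | potassium (E)-alkenyltrifluoroborate derived from 22 (BF3K in place of the dioxaborolane) | CC(=O)C[C@@H]1C(=O)C(CO[Si](C)(C)C(C)(C)C)=CC[C@](C)(CCCC(C)(C)O)[C@H]1/C=C/[B-](F)(F)F.[K+] | intermediate
25 | (5S,6S,7S)-2-({[tert-butyl(dimethyl)silyl]oxy}methyl)-5-(4-hydroxy-4-methylpentyl)-5-methyl-6-[(E)-2-(3-methylbut-2-enoyloxy)ethenyl]-7-(2-oxopropyl)cyclohept-2-en-1-one | CC(=O)C[C@@H]1C(=O)C(CO[Si](C)(C)C(C)(C)C)=CC[C@](C)(CCCC(C)(C)O)[C@H]1/C=C/OC(=O)C=C(C)C | intermediate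
26 | (5S,6S,7S)-2-(hydroxymethyl)-5-(4-hydroxy-4-methylpentyl)-5-methyl-6-[(E)-2-(3-methylbut-2-enoyloxy)ethenyl]-7-(2-oxopropyl)cyclohept-2-en-1-one (CNP0359016.1) | CC(=O)C[C@@H]1C(=O)C(CO)=CC[C@](C)(CCCC(C)(C)O)[C@H]1/C=C/OC(=O)C=C(C)C | target

Total step count: 13. Longest linear sequence: 13 steps (from geraniol 1).

Steps most likely to fail

Step 2. The boron reagent may enolise the cyano ester slowly, or its facial preference may be eroded by the remote nitrile, so that the acid forms with low enantiomeric purity. The fallback sets out from 1 and comes back at 8; it replaces reagent control by a substrate-controlled rearrangement and a classical resolution. Geraniol 1 would be esterified (DCC, DMAP) with 4-(dimethylamino)-4-oxobutanoic acid to (2E)-3,7-dimethylocta-2,6-dien-1-yl 4-(dimethylamino)-4-oxobutanoate F1. Ireland–Claisen rearrangement under the classical conditions (LiN(i-Pr)2, Me3SiCl, THF, −78 °C to rt) should deprotonate the ester in preference to the amide and give, through the same chair, racemic (2S*,3S*)-2-[2-(dimethylamino)-2-oxoethyl]-3-ethenyl-3,7-dimethyloct-6-enoic acid F2. Crystallisation with the appropriate enantiomer of 1-phenylethylamine would give the 1-phenylethylammonium salt of the (2S,3S) acid F3. The liberated acid would be reduced through its mixed anhydride (i-BuOCOCl, N-methylmorpholine; NaBH4) to (3S,4S)-4-ethenyl-3-(hydroxymethyl)-N,N,4,8-tetramethylnon-7-enamide F4, which should lactonise in dilute HCl to 8.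

Step 9. Alkylation of the cycloheptenone enolate may show poor facial selectivity, or proton transfer and γ-deprotonation may compete. The fallback sets out from 13 and comes back at 20; it puts the 2-oxopropyl arm on at the lactone stage. Alkylation of the lactone enolate of 13 (LiN(i-Pr)2, 18, THF, −78 °C) would give, with the bromide entering trans to the C6 substituent, (3R,4S)-4-[(4S)-8-hydroxy-4,8-dimethylnon-1-en-4-yl]-3-(2-methoxyprop-2-en-1-yl)oxolan-2-one F5. Renewed deprotonation and kinetic protonation with 2,6-di-tert-butylphenol from the face away from the quaternary substituent would give the cis-lactone (3S,4S)-4-[(4S)-8-hydroxy-4,8-dimethylnon-1-en-4-yl]-3-(2-methoxyprop-2-en-1-yl)oxolan-2-one F6, which has the C7 configuration of the target. Addition of 15 and work-up with dilute acid would give (4S,5S,6S)-2-({[tert-butyl(dimethyl)silyl]oxy}methyl)-10-hydroxy-5-(hydroxymethyl)-6,10-dimethyl-4-(2-oxopropyl)-6-(prop-2-en-1-yl)undec-1-en-3-one F7, and ring-closing metathesis as in step 8 would give 20.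

Step 8. The 1,1-disubstituted enone terminus may engage the ruthenium carbene slowly, so that intermolecular metathesis through the allyl group or decomposition of the α-methylene ketone wins. The fallback sets out from 13 and comes back at 17; it closes an unsubstituted enone and adds the hydroxymethyl carbon afterwards. Addition of vinyllithium (from bromoethene and t-BuLi) to 13 and trapping with Et3SiCl would give (5S,6S)-10-hydroxy-6,10-dimethyl-6-(prop-2-en-1-yl)-5-{[(triethylsilyl)oxy]methyl}undec-1-en-3-one F8. Ring-closing metathesis to a disubstituted enone (second-generation Grubbs catalyst) would give (5S,6S)-5-(4-hydroxy-4-methylpentyl)-5-methyl-6-{[(triethylsilyl)oxy]methyl}cyclohept-2-en-1-one F9. Morita–Baylis–Hillman hydroxymethylation (aqueous formaldehyde, imidazole) would give (5S,6S)-2-(hydroxymethyl)-5-(4-hydroxy-4-methylpentyl)-5-methyl-6-{[(triethylsilyl)oxy]methyl}cyclohept-2-en-1-one F10, and silylation (t-BuMe2SiCl, imidazole) would give 17.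

Further compounds
F1 | step 2 | (2E)-3,7-dimethylocta-2,6-dien-1-yl 4-(dimethylamino)-4-oxobutanoate | CC(C)=CCC/C(C)=C/COC(=O)CCC(=O)N(C)C
F2 | step 2 | racemic (2S*,3S*)-2-[2-(dimethylamino)-2-oxoethyl]-3-ethenyl-3,7-dimethyloct-6-enoic acid (both enantiomers) | OC(=O)[C@@H](CC(=O)N(C)C)[C@](C)(C=C)CCC=C(C)C.OC(=O)[C@H](CC(=O)N(C)C)[C@@](C)(C=C)CCC=C(C)C
F3 | step 2 | 1-phenylethylammonium (2S,3S)-2-[2-(dimethylamino)-2-oxoethyl]-3-ethenyl-3,7-dimethyloct-6-enoate (one enantiomer of the amine, its stereocentre left unspecified in the SMILES) | CN(C)C(=O)C[C@H](C([O-])=O)[C@](C)(C=C)CCC=C(C)C.CC([NH3+])c1ccccc1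
F4 | step 2 | (3S,4S)-4-ethenyl-3-(hydroxymethyl)-N,N,4,8-tetramethylnon-7-enamide | CN(C)C(=O)C[C@H](CO)[C@](C)(C=C)CCC=C(C)C
F5 | step 9 | (3R,4S)-4-[(4S)-8-hydroxy-4,8-dimethylnon-1-en-4-yl]-3-(2-methoxyprop-2-en-1-yl)oxolan-2-one | O=C1[C@H](CC(OC)=C)[C@H](CO1)[C@](C)(CC=C)CCCC(C)(C)O
F6 | step 9 | (3S,4S)-4-[(4S)-8-hydroxy-4,8-dimethylnon-1-en-4-yl]-3-(2-methoxyprop-2-en-1-yl)oxolan-2-one | O=C1[C@@H](CC(OC)=C)[C@H](CO1)[C@](C)(CC=C)CCCC(C)(C)O
F7 | step 9 | (4S,5S,6S)-2-({[tert-butyl(dimethyl)silyl]oxy}methyl)-10-hydroxy-5-(hydroxymethyl)-6,10-dimethyl-4-(2-oxopropyl)-6-(prop-2-en-1-yl)undec-1-en-3-one | C=C(CO[Si](C)(C)C(C)(C)C)C(=O)[C@@H](CC(C)=O)[C@H](CO)[C@](C)(CC=C)CCCC(C)(C)O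
F8 | step 8 | (5S,6S)-10-hydroxy-6,10-dimethyl-6-(prop-2-en-1-yl)-5-{[(triethylsilyl)oxy]methyl}undec-1-en-3-one | C=CC(=O)C[C@H](CO[Si](CC)(CC)CC)[C@](C)(CC=C)CCCC(C)(C)O
F9 | step 8 | (5S,6S)-5-(4-hydroxy-4-methylpentyl)-5-methyl-6-{[(triethylsilyl)oxy]methyl}cyclohept-2-en-1-one | C1C(=O)C=CC[C@](C)(CCCC(C)(C)O)[C@H]1CO[Si](CC)(CC)CC
F10 | step 8 | (5S,6S)-2-(hydroxymethyl)-5-(4-hydroxy-4-methylpentyl)-5-methyl-6-{[(triethylsilyl)oxy]methyl}cyclohept-2-en-1-one | C1C(=O)C(CO)=CC[C@](C)(CCCC(C)(C)O)[C@H]1CO[Si](CC)(CC)CC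
A1 | direct plan | (S)-4-(4-hydroxy-4-methylpentyl)-4-methylcyclohept-2-en-1-one | O=C1CCC[C@](C)(CCCC(C)(C)O)C=C1
A2 | direct plan | (2S,3R,4S)-4-(4-hydroxy-4-methylpentyl)-2-(2-methoxyprop-2-en-1-yl)-4-methyl-3-[(E)-2-(trimethylsilyl)ethenyl]cycloheptan-1-one | COC(=C)C[C@@H]1C(=O)CCC[C@](C)(CCCC(C)(C)O)[C@H]1/C=C/[Si](C)(C)C
A3 | direct plan | (5S,6R,7S)-2-(hydroxymethyl)-5-(4-hydroxy-4-methylpentyl)-6-[(E)-2-iodoethenyl]-5-methyl-7-(2-oxopropyl)cyclohept-2-en-1-one | CC(=O)C[C@@H]1C(=O)C(CO)=CC[C@](C)(CCCC(C)(C)O)[C@H]1/C=C/I
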